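**Plan**

- Retrosynthesis: the O1–C2 bond of ring C is cut first (phenol oxidation, then oxa-conjugate addition), next the aryl ketone bond C4–C4a (aryllithium plus Weinreb amide), then C2–C1' (aryl Grignard plus glycidate) and the C6–prenyl bond.
- Enabling feature: C2 is benzylic to ring B and para to the 4'-hydroxyl, so taking two electrons and two protons from that phenol makes C2 the electrophilic end of a para-quinone methide, six atoms from the C8a hydroxyl of ring A.
- Forward, ring A: from resorcinol. The prenyl group goes between two MOM ethers, the third oxygen is added by C–H borylation/oxidation and kept apart as a THP ether, so that only O8a is free later and the prenyl group ends at C6.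
- Forward, ring B and assembly: ring B comes from 5-bromo-2-hydroxy-3-methoxybenzaldehyde; the two arenes are joined at C4–C4a as an α-silyloxy dihydrochalcone, both THP ethers are removed together, and ring C closes last.
- Stereochemistry: C3 (R) is taken from methyl (R)-glycidate and is never a reacting centre afterwards; C2 (R) arises in the ring closure, trans to C3, under substrate control.

Key step: step 13

Remark on the chemistry: the acetal carbon of each THP (oxan-2-yl) ether is not controlled. THP-bearing compounds are carried as mixtures of acetal epimers, their SMILES leave that carbon undefined, and the mixtures converge in step 12.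

**Ring A fragment**

Step 1
Reactants: 1 resorcinol
Product: 2 1,3-bis(methoxymethoxy)benzene
Conditions: NaH (2.4 equiv), MOMCl (2.4 equiv), DMF, 0 °C → rt
Reagents that add atoms: chloromethyl methyl ether, COCCl
Why: Double Williamson O-alkylation of the bis-phenoxide installs the MOM ethers that later direct lithiation and come off with acid at the end.

Step 2
Reactants: 2 1,3-bis(methoxymethoxy)benzene; 3 prenyl bromide (1-bromo-3-methylbut-2-ene)
Product: 5 1,3-bis(methoxymethoxy)-2-(3-methylbut-2-en-1-yl)benzene, via aryllithium 4 (not isolated)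
Conditions: n-BuLi (1.1 equiv), THF, 0 °C → rt; CuBr·SMe2 (10 mol%), 3 (1.2 equiv), −78 °C → rt
Reagents that add atoms: none
Why: Directed ortho-metalation removes the proton flanked by both MOM ethers, and copper-catalysed SN2 allylation of the aryllithium with the primary allylic bromide should give the linear prenyl group.

Step 3
Reactants: 5 1,3-bis(methoxymethoxy)-2-(3-methylbut-2-en-1-yl)benzene
Product: 7 3,5-bis(methoxymethoxy)-4-(3-methylbut-2-en-1-yl)phenol, via aryl pinacol boronate 6 (not isolated)
Conditions: [Ir(OMe)(cod)]2 (1.5 mol%), 4,4'-di-tert-butyl-2,2'-bipyridine (3 mol%), B2pin2 (0.6 equiv), THF, 65 °C; then aq. NaOH, H2O2 (30%), 0 °C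
Reagents that add atoms: hydrogen peroxide, OO
Why: Sterically controlled iridium-catalysed arene C–H borylation should occur at C5, the only ring C–H without an ortho substituent, and alkaline peroxide then turns C–B into C–O without touching the trisubstituted olefin, which supplies the one oxygen that can be protected differently from the other two.

Step 4
Reactants: 7 3,5-bis(methoxymethoxy)-4-(3-methylbut-2-en-1-yl)phenol
Product: 8 2-[3,5-bis(methoxymethoxy)-4-(3-methylbut-2-en-1-yl)phenoxy]oxane
Conditions: 3,4-dihydro-2H-pyran (1.5 equiv), PPTS (5 mol%), CH2Cl2, rt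
Reagents that add atoms: 3,4-dihydro-2H-pyran, C1=COCCC1
Why: Acid-catalysed addition of the phenol to the enol ether (tetrahydropyranylation) gives an acetal that directs lithiation and is far more acid-labile than an aryl MOM ether.

**Ring B fragment**

Step 5
Reactants: 9 5-bromo-2-hydroxy-3-methoxybenzaldehyde
Product: 10 5-bromo-3-methoxy-2-(oxan-2-yloxy)benzaldehyde
Conditions: 3,4-dihydro-2H-pyran (2 equiv), PPTS (10 mol%), CH2Cl2, 40 °C
Reagents that add atoms: 3,4-dihydro-2H-pyran, C1=COCCC1
Why: The same acid-catalysed tetrahydropyranylation places the labile acetal on the oxygen that becomes O4'.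

Step 6
Reactants: 10 5-bromo-3-methoxy-2-(oxan-2-yloxy)benzaldehyde
Product: 12 5-bromo-3-methoxy-2-(oxan-2-yloxy)phenol, via aryl formate 11 (not isolated)
Conditions: mCPBA (1.3 equiv), NaHCO3 (2 equiv), CH2Cl2, 0 °C → rt; then MeOH, Et3N (cat.), rt
Reagents that add atoms: 3-chloroperoxybenzoic acid, OOC(=O)c1cccc(Cl)c1
Why: Baeyer–Villiger oxidation with aryl migration (favoured by the ortho alkoxy group) gives the aryl formate, which methanol cleaves to the phenol, while the bicarbonate buffer keeps the THP acetal intact.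

Step 7
Reactants: 12 5-bromo-3-methoxy-2-(oxan-2-yloxy)phenol
Product: 13 2-[4-bromo-2-methoxy-6-(methoxymethoxy)phenoxy]oxane
Conditions: NaH (1.2 equiv), MOMCl (1.2 equiv), DMF, 0 °C → rt
Reagents that add atoms: chloromethyl methyl ether, COCCl
Why: Williamson O-alkylation of the phenoxide puts the robust acetal on the oxygen that becomes O5'.

Step 8
Reactants: 13 2-[4-bromo-2-methoxy-6-(methoxymethoxy)phenoxy]oxane; 14 methyl (2R)-oxirane-2-carboxylate (methyl (R)-glycidate)
Product: 16 methyl (2R)-2-hydroxy-3-[3-methoxy-5-(methoxymethoxy)-4-(oxan-2-yloxy)phenyl]propanoate, via arylmagnesium bromide 15 (not isolated)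
Conditions: Mg turnings, THF, 45 °C; then CuBr·SMe2 (10 mol%), 14 (0.8 equiv), THF, −40 → −10 °C
Reagents that add atoms: none
Why: Magnesium insertion into the unhindered aryl bromide and copper-catalysed SN2 opening of the epoxide at its unsubstituted carbon form the C2–C1' bond, and because the glycidate stereocentre is not attacked its (R) configuration passes unchanged into the future C3.

Step 9
Reactants: 16 methyl (2R)-2-hydroxy-3-[3-methoxy-5-(methoxymethoxy)-4-(oxan-2-yloxy)phenyl]propanoate
Product: 17 methyl (2R)-2-[(tert-butyldimethylsilyl)oxy]-3-[3-methoxy-5-(methoxymethoxy)-4-(oxan-2-yloxy)phenyl]propanoate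
Conditions: TBSCl (1.3 equiv), imidazole (2.5 equiv), DMF, rt
Reagents that add atoms: tert-butyldimethylsilyl chloride, CC(C)(C)[Si](C)(C)Cl
Why: Standard silylation of a secondary alcohol masks the hydroxyl for the organolithium step and for the oxidation.

Step 10
Reactants: 17 methyl (2R)-2-[(tert-butyldimethylsilyl)oxy]-3-[3-methoxy-5-(methoxymethoxy)-4-(oxan-2-yloxy)phenyl]propanoate
Product: 18 (2R)-2-[(tert-butyldimethylsilyl)oxy]-N-methoxy-3-[3-methoxy-5-(methoxymethoxy)-4-(oxan-2-yloxy)phenyl]-N-methylpropanamide
Conditions: MeNH(OMe)·HCl (1.5 equiv), i-PrMgCl (3.0 equiv), THF, −20 → 0 °C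
Reagents that add atoms: N,O-dimethylhydroxylamine hydrochloride, CNOC.Cl
Why: Aminolysis of the ester by the chloromagnesium amide made in situ (Weinreb amide formation) is known to leave α-silyloxy stereocentres intact at low temperature.

**Assembly and endgame**

Step 11
Reactants: 8 2-[3,5-bis(methoxymethoxy)-4-(3-methylbut-2-en-1-yl)phenoxy]oxane; 18 Weinreb amide
Product: 20 (2R)-1-[2,4-bis(methoxymethoxy)-3-(3-methylbut-2-en-1-yl)-6-(oxan-2-yloxy)phenyl]-2-[(tert-butyldimethylsilyl)oxy]-3-[3-methoxy-5-(methoxymethoxy)-4-(oxan-2-yloxy)phenyl]propan-1-one, via aryllithium 19 (not isolated)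
Conditions: 8 (1.3 equiv), n-BuLi (1.25 equiv), THF, 0 °C; then 18, −78 → 0 °C
Reagents that add atoms: none
Why: Directed ortho-metalation of 8 can only occur at the two equivalent positions between the THP and MOM ethers, and the Weinreb ketone synthesis stops at the ketone through the chelated tetrahedral intermediate, so the acyl group ends next to the THP-protected oxygen and C3 is untouched.

Step 12
Reactants: 20 bis-THP ketone
Product: 21 (2R)-2-[(tert-butyldimethylsilyl)oxy]-1-[6-hydroxy-2,4-bis(methoxymethoxy)-3-(3-methylbut-2-en-1-yl)phenyl]-3-[4-hydroxy-3-methoxy-5-(methoxymethoxy)phenyl]propan-1-one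
Conditions: PPTS (20 mol%), MeOH, 40 °C
Reagents that add atoms: none
Why: Acid-catalysed transacetalisation to methanol cleaves both aryl THP ethers under conditions too mild for aryl MOM ethers or the secondary silyl ether, freeing exactly the 4'-phenol that is to be oxidised and the C8a phenol that is to add.

Step 13
Reactants: 21 α-silyloxy dihydrochalcone with free 4'- and C8a-hydroxyls
Product: 23 (2R,3R)-3-[(tert-butyldimethylsilyl)oxy]-2-[4-hydroxy-3-methoxy-5-(methoxymethoxy)phenyl]-5,7-bis(methoxymethoxy)-6-(3-methylbut-2-en-1-yl)-2,3-dihydro-4H-chromen-4-one, via para-quinone methide 22 (not isolated)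
Conditions: undivided cell, graphite anode, Pt cathode, constant current (about 2.1 F/mol), n-Bu4NBF4 (0.1 M), CH2Cl2/(CF3)2CHOH 4:1, 0 °C
Reagents that add atoms: none
Why: Proposed new method: the ring-B phenol loses two electrons and two protons at the anode (phenoxonium ion, then loss of the C2 proton) to give para-quinone methide 22, and the ring-A hydroxyl on C8a adds to its exocyclic carbon C2, forming O1–C2 and restoring the aromaticity of ring B. The closest known reactions are the quinone-mediated oxidative cyclisation of 1-(2-hydroxyaryl)-3-(4-hydroxyaryl)propanes to flavans and the anodic benzylic alkoxylation of 4-alkyl-2,6-dialkoxyphenols, both of which pass through such a quinone methide; what is new is the intramolecular capture next to a ketone on an α-silyloxy dihydrochalcone. Ring C closes in a 6-exo-trig oxa-conjugate addition. The new C2 centre is controlled by the existing C3 centre: a chair-like closure with the silyloxy and aryl groups both equatorial should give the 2,3-trans (2R,3R) isomer, and since 23 keeps its free 4'-hydroxyl a cis isomer can reopen to 22 and drain to the more stable trans compound. The step needs oxidation of ring B only, which its electron-rich 2,6-dioxygenated phenol secures against the acylated, hydrogen-bonded ring-A phenol and the prenyl olefin (charge limited to about two faradays per mole, ortho positions blocked against radical coupling), and it needs closure through O8a only, which is secured because the other ortho oxygen of ring A is a MOM ether. No base is added, so that the quinone methide is captured in the weakly acidic fluoroalcohol medium before it can tautomerise to the achiral α-silyloxychalcone.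

Step 14
Reactants: 23 protected dihydroflavonol
Product: 24 (2R,3R)-2-(3,4-dihydroxy-5-methoxyphenyl)-3,5,7-trihydroxy-6-(3-methylbut-2-en-1-yl)-2,3-dihydro-4H-chromen-4-one
Conditions: conc. HCl (aq), MeOH, 45 °C
Reagents that add atoms: none
Why: Acid-catalysed acetal exchange with methanol removes the three aryl MOM ethers and the same medium solvolyses the secondary silyl ether, conditions that are standard for MOM removal on prenylated flavonoids and that should leave the trans C2/C3 arrangement, the stable one, unchanged.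

**Compound list**

1 | resorcinol | Oc1cccc(O)c1 | starting material
2 | 1,3-bis(methoxymethoxy)benzene | COCOc1cccc(OCOC)c1 | intermediate
3 | prenyl bromide (1-bromo-3-methylbut-2-ene) | CC(C)=CCBr | starting material
4 | [2,6-bis(methoxymethoxy)phenyl]lithium (formed in situ) | [Li]c1c(OCOC)cccc1OCOC | intermediate
5 | 1,3-bis(methoxymethoxy)-2-(3-methylbut-2-en-1-yl)benzene | COCOc1cccc(OCOC)c1CC=C(C)C | intermediate
6 | 2-[3,5-bis(methoxymethoxy)-4-(3-methylbut-2-en-1-yl)phenyl]-4,4,5,5-tetramethyl-1,3,2-dioxaborolane (formed in situ) | COCOc1cc(B2OC(C)(C)C(C)(C)O2)cc(OCOC)c1CC=C(C)C | intermediate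
7 | 3,5-bis(methoxymethoxy)-4-(3-methylbut-2-en-1-yl)phenol | COCOc1cc(O)cc(OCOC)c1CC=C(C)C | intermediate
8 | 2-[3,5-bis(methoxymethoxy)-4-(3-methylbut-2-en-1-yl)phenoxy]oxane (racemic acetal) | COCOc1cc(OC2CCCCO2)cc(OCOC)c1CC=C(C)C | intermediate
9 | 5-bromo-2-hydroxy-3-methoxybenzaldehyde | COc1cc(Br)cc(C=O)c1O | starting material
10 | 5-bromo-3-methoxy-2-(oxan-2-yloxy)benzaldehyde (racemic acetal) | COc1cc(Br)cc(C=O)c1OC1CCCCO1 | intermediate
11 | 5-bromo-3-methoxy-2-(oxan-2-yloxy)phenyl formate (formed in situ) | COc1cc(Br)cc(OC=O)c1OC1CCCCO1 | intermediate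
12 | 5-bromo-3-methoxy-2-(oxan-2-yloxy)phenol (racemic acetal) | COc1cc(Br)cc(O)c1OC1CCCCO1 | intermediate
13 | 2-[4-bromo-2-methoxy-6-(methoxymethoxy)phenoxy]oxane (racemic acetal) | COCOc1cc(Br)cc(OC)c1OC1CCCCO1 | intermediate
14 | methyl (2R)-oxirane-2-carboxylate (methyl (R)-glycidate) | COC(=O)[C@H]1CO1 | starting material
15 | [3-methoxy-5-(methoxymethoxy)-4-(oxan-2-yloxy)phenyl]magnesium bromide (formed in situ) | COCOc1cc([Mg]Br)cc(OC)c1OC1CCCCO1 | intermediate
16 | methyl (2R)-2-hydroxy-3-[3-methoxy-5-(methoxymethoxy)-4-(oxan-2-yloxy)phenyl]propanoate (acetal epimers) | COC(=O)[C@H](O)Cc1cc(OC)c(OC2CCCCO2)c(OCOC)c1 | intermediate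
17 | methyl (2R)-2-[(tert-butyldimethylsilyl)oxy]-3-[3-methoxy-5-(methoxymethoxy)-4-(oxan-2-yloxy)phenyl]propanoate (acetal epimers) | COC(=O)[C@H](O[Si](C)(C)C(C)(C)C)Cc1cc(OC)c(OC2CCCCO2)c(OCOC)c1 | intermediate
18 | (2R)-2-[(tert-butyldimethylsilyl)oxy]-N-methoxy-3-[3-methoxy-5-(methoxymethoxy)-4-(oxan-2-yloxy)phenyl]-N-methylpropanamide (acetal epimers) | CON(C)C(=O)[C@H](O[Si](C)(C)C(C)(C)C)Cc1cc(OC)c(OC2CCCCO2)c(OCOC)c1 | intermediate
19 | [2,4-bis(methoxymethoxy)-3-(3-methylbut-2-en-1-yl)-6-(oxan-2-yloxy)phenyl]lithium (formed in situ) | [Li]c1c(OC2CCCCO2)cc(OCOC)c(CC=C(C)C)c1OCOC | intermediate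
20 | (2R)-1-[2,4-bis(methoxymethoxy)-3-(3-methylbut-2-en-1-yl)-6-(oxan-2-yloxy)phenyl]-2-[(tert-butyldimethylsilyl)oxy]-3-[3-methoxy-5-(methoxymethoxy)-4-(oxan-2-yloxy)phenyl]propan-1-one (acetal epimers) | COCOc1cc(OC2CCCCO2)c(C(=O)[C@H](O[Si](C)(C)C(C)(C)C)Cc2cc(OC)c(OC3CCCCO3)c(OCOC)c2)c(OCOC)c1CC=C(C)C | intermediate
21 | (2R)-2-[(tert-butyldimethylsilyl)oxy]-1-[6-hydroxy-2,4-bis(methoxymethoxy)-3-(3-methylbut-2-en-1-yl)phenyl]-3-[4-hydroxy-3-methoxy-5-(methoxymethoxy)phenyl]propan-1-one | COCOc1cc(O)c(C(=O)[C@H](O[Si](C)(C)C(C)(C)C)Cc2cc(OC)c(O)c(OCOC)c2)c(OCOC)c1CC=C(C)C | intermediate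
22 | (2R)-2-[(tert-butyldimethylsilyl)oxy]-1-[6-hydroxy-2,4-bis(methoxymethoxy)-3-(3-methylbut-2-en-1-yl)phenyl]-3-[3-methoxy-5-(methoxymethoxy)-4-oxocyclohexa-2,5-dien-1-ylidene]propan-1-one (para-quinone methide, formed in situ, exocyclic alkene geometry undefined) | COCOc1cc(O)c(C(=O)[C@H](O[Si](C)(C)C(C)(C)C)C=C2C=C(OC)C(=O)C(OCOC)=C2)c(OCOC)c1CC=C(C)C | intermediate
23 | (2R,3R)-3-[(tert-butyldimethylsilyl)oxy]-2-[4-hydroxy-3-methoxy-5-(methoxymethoxy)phenyl]-5,7-bis(methoxymethoxy)-6-(3-methylbut-2-en-1-yl)-2,3-dihydro-4H-chromen-4-one | COc1cc([C@H]2Oc3cc(OCOC)c(CC=C(C)C)c(OCOC)c3C(=O)[C@@H]2O[Si](C)(C)C(C)(C)C)cc(OCOC)c1O | intermediate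
24 | (2R,3R)-2-(3,4-dihydroxy-5-methoxyphenyl)-3,5,7-trihydroxy-6-(3-methylbut-2-en-1-yl)-2,3-dihydro-4H-chromen-4-one | COc1cc([C@H]2Oc3cc(O)c(CC=C(C)C)c(O)c3C(=O)[C@@H]2O)cc(O)c1O | target

**Step count and risks**

Total: 14 steps. Longest linear sequence: 10 steps (9 → 24, steps 5–14); the ring-A branch (steps 1–4) joins at step 11.

Steps most likely to fail:

1. Step 13 (proposed new method). The electrode process may not stop at 23: the product is itself a 4-alkyl-2,6-dialkoxyphenol and can be oxidised further, phenoxyl radicals may foul the anode, and the quinone methide may tautomerise before it is captured. The fallback separates oxidation from ring closure and uses known chemistry. It sets out from 21: one equivalent of 2,3-dichloro-5,6-dicyano-1,4-benzoquinone in CH2Cl2/MeOH at 0 °C, the established quinone dehydrogenation of 4-alkyl-2,6-dialkoxyphenols with capture by methanol, should give the C2 methyl ether F1 as a mixture of epimers at the new carbon. F1 is isolated and then ionised with catalytic camphorsulfonic acid in CH2Cl2 at 0 °C. Ionisation of a benzylic oxygen leaving group para to a phenol with capture by the ortho hydroxyl of the aroyl ring is the way dihydroflavonols are closed from β-oxygenated dihydrochalcones, and it returns the route to 23.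

2. Step 3. The iridium boryl hydride species may hydroborate or isomerise the prenyl olefin in competition with arene borylation. The fallback introduces the oxygen before the olefin and sets out from 2. The same borylation–oxidation, now on an olefin-free arene, should give via the pinacol boronate F2 the known 3,5-bis(methoxymethoxy)phenol F3. Silylation (TIPSCl, imidazole, DMF) gives the TIPS ether F4, whose bulky, non-coordinating silyloxy group leaves the position between the two MOM ethers as the only site for n-BuLi. Lithiation to the aryllithium F5 and copper-catalysed prenylation with 3 give the prenylated TIPS ether F6, and TBAF in THF returns the route to phenol 7.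

3. Step 11. The di-ortho-substituted aryllithium may add slowly to the hindered Weinreb amide and instead deprotonate it at the α-carbon or fragment its N–O unit. The fallback sets out from 18 and 8 and goes through a less hindered electrophile. DIBAL-H (THF, −78 °C) reduces 18 to the aldehyde F7, which is used at once. Aryllithium 19 (from 8 as in step 11) adds at −78 °C to give the carbinol F8 as a mixture of epimers at the new carbinol carbon. Dess–Martin periodinane (NaHCO3, CH2Cl2) oxidises F8 to ketone 20, where the route is rejoined.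

**Further compounds**

F1 | step 13 | (2R)-2-[(tert-butyldimethylsilyl)oxy]-1-[6-hydroxy-2,4-bis(methoxymethoxy)-3-(3-methylbut-2-en-1-yl)phenyl]-3-[4-hydroxy-3-methoxy-5-(methoxymethoxy)phenyl]-3-methoxypropan-1-one (C3 epimers) | COCOc1cc(O)c(C(=O)[C@H](O[Si](C)(C)C(C)(C)C)C(OC)c2cc(OC)c(O)c(OCOC)c2)c(OCOC)c1CC=C(C)C
F2 | step 3 | 2-[3,5-bis(methoxymethoxy)phenyl]-4,4,5,5-tetramethyl-1,3,2-dioxaborolane | COCOc1cc(B2OC(C)(C)C(C)(C)O2)cc(OCOC)c1
F3 | step 3 | 3,5-bis(methoxymethoxy)phenol | COCOc1cc(O)cc(OCOC)c1
F4 | step 3 | [3,5-bis(methoxymethoxy)phenoxy]tri(propan-2-yl)silane | COCOc1cc(O[Si](C(C)C)(C(C)C)C(C)C)cc(OCOC)c1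
F5 | step 3 | [2,6-bis(methoxymethoxy)-4-{[tri(propan-2-yl)silyl]oxy}phenyl]lithium | [Li]c1c(OCOC)cc(O[Si](C(C)C)(C(C)C)C(C)C)cc1OCOC
F6 | step 3 | [3,5-bis(methoxymethoxy)-4-(3-methylbut-2-en-1-yl)phenoxy]tri(propan-2-yl)silane | COCOc1cc(O[Si](C(C)C)(C(C)C)C(C)C)cc(OCOC)c1CC=C(C)C
F7 | step 11 | (2R)-2-[(tert-butyldimethylsilyl)oxy]-3-[3-methoxy-5-(methoxymethoxy)-4-(oxan-2-yloxy)phenyl]propanal | O=C[C@H](O[Si](C)(C)C(C)(C)C)Cc1cc(OC)c(OC2CCCCO2)c(OCOC)c1
F8 | step 11 | (2R)-1-[2,4-bis(methoxymethoxy)-3-(3-methylbut-2-en-1-yl)-6-(oxan-2-yloxy)phenyl]-2-[(tert-butyldimethylsilyl)oxy]-3-[3-methoxy-5-(methoxymethoxy)-4-(oxan-2-yloxy)phenyl]propan-1-ol (C1 epimers) | COCOc1cc(OC2CCCCO2)c(C(O)[C@H](O[Si](C)(C)C(C)(C)C)Cc2cc(OC)c(OC3CCCCO3)c(OCOC)c2)c(OCOC)c1CC=C(C)C
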